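## Structural features

The target is a linear trimer of acylphloroglucinols: three fully substituted benzene rings joined by two CH2 bridges. Ring A (central) carries a butanoyl group at C1, hydroxyls at C2, C4 and C6, and the two bridges at C3 and C5. Rings B and C (outer, identical) carry the bridge at C1', hydroxyls at C2' and C4' on either side of a butanoyl group at C3', a methyl at C5' and a methoxy at C6'. There is no stereocentre, so no stereocentres stand next to each other; a mirror plane runs through C1 and C4 of ring A. The fragile parts are the electron-rich phenol nuclei, which oxidise in air under basic conditions, and the diarylmethane bridges, which strong acid or hot alkali can cleave or scramble. The difficulty is regiochemical: all eighteen ring carbons are substituted, two of nine phenolic oxygens are methylated, and two identical outer rings must be attached to ring A without statistical coupling. The key step uses the fact that C3–C4 and C5–C6 of ring A are the same two-carbon unit, a carbon with an arylmethyl arm next to a carbon with oxygen. Both units come from one arylmethyl siloxyalkyne, used once as such (C3–C4) and once as a cyclobutenone (C5–C6, with C1–C2 supplied by ketene).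

## Logic of the disconnections

23 to 22: the four benzyl C–O bonds on O2' and O4' of both outer rings are cut. The free polyphenol is sensitive to air, acid and base, so the outer-ring hydroxyls stay masked until the end. The forward step must be neutral and must spare three aryl ketones and the bridges, which points to hydrogenolysis.

22 to 19 and 20: the C1–C(=O) bond of ring A is cut. C1 is the only hydrogen-bearing ring carbon of 19 and sits in a free phloroglucinol nucleus, so ring A needs no acyl group while it is built. The forward acylation must avoid AlCl3, which cleaves benzyl ethers ortho to a carbonyl and would release benzyl cations able to alkylate C1; 20 with HCl meets this demand, the ketone forming through 21.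

19 to 18: two aryl O–Si bonds on ring A and two enol O–Si bonds on the outer rings are cut. All four silyl groups fall to one fluoride treatment, so unmasking the outer ketones costs no extra step. The forward step needs buffering and exclusion of air.

18 to 13 and 11: the bonds C2–C3 and C4–C5 of ring A are cut; C1–C2 opens and re-forms during the cascade through 14, 15, 16 and 17. This halves the molecule into two partners that share one precursor and places all three oxygens and both arms by connectivity. The forward step demands one regiochemical event, the ketene–alkyne cycloaddition, plus thermal tolerance of both partners. Tracing the mechanism atom by atom confirms that 13 and 11 give exactly the substitution pattern of 18.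

13 to 11 and 12: the bonds C2–C5 and C6–C1 of the four-membered ring (ring A numbering) are cut. The same alkyne serves twice, and the forward [2+2] step has the same polar bias as the key step.

11 to 8: the O–Si bond and the C–O bond at the alkyne terminus are cut, so the ynol oxygen is introduced by oxidation of an acetylide, through 9 and 10. This needs organolithium reagents, which a free outer-ring butanoyl ketone would not survive. For that reason 8, 11, 13 and 18 carry the ketone as its silyl enol ether, with the carbon skeleton unchanged.

8 to 7 to 6: the enol O–Si bond and then the two benzyl C–O bonds are cut. These are routine protections, in an order that keeps the alkyne and ketone untouched.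

6 to 4 and 5: the C1'–CH2 bond is cut. C1' is the only free nuclear carbon of 4 and is ortho and para to phenoxide oxygens. The forward step must favour C- over O-alkylation.

4 to 3 to 1 and 2: the O–CH3 bond at the oxygen para to the ketone and then the aryl–acyl bond are cut. The forward steps rely on the higher acidity of the non-chelated hydroxyl and on the equivalence of the two free carbons of 1.

## Other disconnections considered

Alternative 1: The cut is C1'–C2' and C3'–C4' in both outer rings, which are then made last from chains attached to a finished ring A. In the forward key step the bis(β-keto ester) A2 would be deprotonated twice on each chain, and the two γ-carbanions (C1') acylated by the ester group of methyl 3-oxohexanoate A3, itself present as its enolate. Each triketo ester would then close by Claisen condensation of C3' onto the C4' ester to give A1.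
- In its favour: ring A carries its butanoyl group from the start, so no late acylation is needed, which is better than the chosen plan. Only a twofold O-methylation at C6' and a hydrogenolysis would follow, one operation fewer than the three after step 8.
- Against it: four C–C bonds must form from a polyanion and an ester made less electrophilic by its own enolate. Proton transfer among the acidic sites and aldol-type closure to resorcinol rings are expected to compete. The selective methylation that the chosen plan does early on a small compound (step 2) would fall twice on a late intermediate, and A2 needs several steps.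
- Comparison: both plans use the twin symmetry. This one relies on strongly basic ionic condensations, the chosen one on a neutral pericyclic cascade with one polarity-controlled cycloaddition. Total step counts are probably similar.

Alternative 2: The cut is C1–C2, C3–C4 and C5–C6 of ring A, which gives three alkynes. In the forward key step two molecules of the ynol ether A5 and one of the ynone A6 would be cyclotrimerised by the cationic rhodium complex A7, [Rh(cod)2]BF4, together with a chelating bisphosphine, to give A4.
- In its favour: it is the most convergent plan. Ring A forms with its butanoyl group in place and a single hydrogenolysis would finish the synthesis, so it is better than the chosen plan on the steps after the key step. It needs neither 12 nor a cyclobutenone.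
- Against it: nothing in the alkynes enforces the 2:1 cross-selection or the head-to-tail orientation, so homotrimers and 1,2,4-oxygenated isomers are expected. Benzyl ynol ethers are prone to sigmatropic rearrangement to ketenes on mild warming, and hexasubstituted benzenes from three internal alkynes are demanding for a catalyst such as A7. Making A5 meets the same ketone problem as making 11.
- Comparison: the structural idea is the same. The chosen plan spends extra steps (step 7 and the late acylation) to replace a three-component selectivity problem with two successive two-component cycloadditions, each with a built-in polar bias.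

Alternative 3: The cut is C2'–C3' in both outer rings, each of which is drawn from an isomeric 2-pyranone. In the forward key step magnesium dimethoxide A10, Mg(OMe)2, would open both lactones of A9 at the carbonyl. Each diketone carbanion C3' would then attack the new C2' ester, and aromatisation would give A8.
- In its favour: the C6' methoxy comes from the 4-methoxy group of the pyranone, so no selective methylation is needed, which is better than step 2. Ring A is complete and one hydrogenolysis would finish, which is better than three steps. The rearrangement type is known for single rings.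
- Against it: A9 contains two fully substituted pyranones that must each be built and joined at C3 to a ring A bis-electrophile, which is likely to cost more steps than the chosen route. Both rings must rearrange in one molecule under the basic conditions set by A10, and incomplete reaction or re-lactonisation would lose material.
- Comparison: this plan is shorter after the key step and longer before it. It is an ionic, base-mediated closure of the outer rings, against a thermal pericyclic closure of ring A.

Key step: step 8

Remarks on the chemistry:
- Ring A is numbered C1 to C6 and the outer rings C1' to C6' as above; where atoms of the four-membered ring of 13 are discussed, ring A numbering is used (C2 carbonyl carbon, C5 arm-bearing carbon, C6 siloxy carbon, C1 the CH2 group).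
- Ar-e = 2,4-bis(benzyloxy)-3-[(1Z)-1-{[tert-butyl(dimethyl)silyl]oxy}but-1-en-1-yl]-6-methoxy-5-methylphenyl.
- Ar-k = 2,4-bis(benzyloxy)-3-butanoyl-6-methoxy-5-methylphenyl.
- Assumption: the silyl enol ether is drawn as the Z isomer expected from soft enolisation; its geometry is erased in step 9 and does not affect the route.
- Ketene 12 is not sold; it is generated from acetone in a ketene lamp just before use.
- About half of 11 goes into step 7 and the rest into step 8.

## Route

Step 1
Reactants: 1 2,4,6-trihydroxytoluene; 2 butanoyl chloride
Product: 3 1-(2,4,6-trihydroxy-3-methylphenyl)butan-1-one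
Conditions: AlCl3, PhNO2, rt → 60 °C; aq. HCl
Reagents that add atoms: none
Why: Friedel–Crafts C-acylation of a phloroglucinol; the two free ring carbons of 1 are equivalent, the first acyl group deactivates the ring toward a second, and any O-acyl material should return to carbon by Fries rearrangement under the same conditions.

Step 2
Reactants: 3 1-(2,4,6-trihydroxy-3-methylphenyl)butan-1-one
Product: 4 1-(2,6-dihydroxy-4-methoxy-3-methylphenyl)butan-1-one (aspidinol)
Conditions: Me2SO4 (1 equiv), K2CO3, acetone, rt
Reagents that add atoms: dimethyl sulfate, COS(=O)(=O)OC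
Why: Williamson O-methylation; the hydroxyl para to the carbonyl is the most acidic and the only one not hydrogen-bonded to the ketone, so one equivalent of methylating agent with a weak base should take it in preference to the two chelated ortho hydroxyls.

Step 3
Reactants: 4 1-(2,6-dihydroxy-4-methoxy-3-methylphenyl)butan-1-one; 5 3-bromoprop-1-yne (propargyl bromide)
Product: 6 1-[2,6-dihydroxy-4-methoxy-3-methyl-5-(prop-2-yn-1-yl)phenyl]butan-1-one
Conditions: KOH (10% aq.), 0 °C → rt
Reagents that add atoms: none
Why: Nuclear C-alkylation of an acylphloroglucinol phenoxide by an activated primary halide in water, the reaction type used for C-allylation and C-prenylation of such phenols; hydrogen bonding of water to the phenoxide oxygens should steer the halide to the only hydrogen-bearing ring carbon, which is ortho and para to the two phenoxide oxygens.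

Step 4
Reactants: 6 1-[2,6-dihydroxy-4-methoxy-3-methyl-5-(prop-2-yn-1-yl)phenyl]butan-1-one
Product: 7 1-[2,6-bis(benzyloxy)-4-methoxy-3-methyl-5-(prop-2-yn-1-yl)phenyl]butan-1-one
Conditions: BnBr, K2CO3, DMF, 50 °C
Reagents that add atoms: benzyl bromide, BrCc1ccccc1
Why: Williamson etherification in a dipolar aprotic solvent, which favours O- over C-alkylation; excess halide should benzylate both chelated hydroxyls, and the terminal alkyne is too weakly acidic for K2CO3.

Step 5
Reactants: 7 1-[2,6-bis(benzyloxy)-4-methoxy-3-methyl-5-(prop-2-yn-1-yl)phenyl]butan-1-one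
Product: 8 3-(Ar-e)prop-1-yne
Conditions: TBSOTf, Et3N, CH2Cl2, 0 °C → rt
Reagents that add atoms: tert-butyldimethylsilyl trifluoromethanesulfonate, CC(C)(C)[Si](C)(C)OS(=O)(=O)C(F)(F)F
Why: Soft enolisation with a silyl triflate and a tertiary amine turns the aryl ketone into its silyl enol ether, expected as the Z isomer with the ethyl group turned away from the di-ortho-substituted ring; this masks the one group of 7 that would not survive the organolithium chemistry of step 6, and fluoride removes it in step 9 without an extra operation.

Step 6
Reactants: 8 3-(Ar-e)prop-1-yne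
Product: 11 {[3-(Ar-e)prop-1-yn-1-yl]oxy}tri(propan-2-yl)silane, via lithium acetylide 9 (not isolated), via lithium ynolate 10 (not isolated)
Conditions: n-BuLi, THF, −78 °C; t-BuOOLi (from t-BuOOH and LiN(SiMe3)2), −78 → 0 °C; TIPSOTf, −78 → 0 °C
Reagents that add atoms: tert-butyl hydroperoxide, CC(C)(C)OO; triisopropylsilyl trifluoromethanesulfonate, CC(C)[Si](OS(=O)(=O)C(F)(F)F)(C(C)C)C(C)C
Why: The terminal alkyne is deprotonated, the acetylide carbon attacks an oxygen of lithium tert-butyl peroxide (acetylide oxidation, a known route to lithium ynolates), and the bulky silyl triflate silylates the ynolate on oxygen to give the silyl ynol ether; benzyl ethers and the silyl enol ether should tolerate these conditions at low temperature.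

Step 7
Reactants: 11 {[3-(Ar-e)prop-1-yn-1-yl]oxy}tri(propan-2-yl)silane; 12 ketene (passed in as a gas)
Product: 13 2-[(Ar-e)methyl]-3-{[tri(propan-2-yl)silyl]oxy}cyclobut-2-en-1-one
Conditions: CH2Cl2, 0 °C → rt
Reagents that add atoms: none
Why: [2+2] cycloaddition of ketene with a siloxyalkyne, a known route to 3-siloxycyclobutenones; the nucleophilic β-carbon of 11 attacks the ketene carbonyl carbon and the zwitterion collapses, which fixes the arylmethyl group at C2 and the siloxy group at C3 of the four-membered ring, while the hindered silyl enol ether is too weak a nucleophile to compete.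

Step 8
Reactants: 13 2-[(Ar-e)methyl]-3-{[tri(propan-2-yl)silyl]oxy}cyclobut-2-en-1-one; 11 {[3-(Ar-e)prop-1-yn-1-yl]oxy}tri(propan-2-yl)silane
Product: 18 2,4-bis[(Ar-e)methyl]-3,5-bis{[tri(propan-2-yl)silyl]oxy}phenol, via siloxy vinylketene 14 (not isolated), via 4-vinylcyclobutenone 15 (not isolated), via dienylketene 16 (not isolated), via cyclohexa-2,4-dienone 17 (not isolated)
Conditions: toluene, 80 → 110 °C, argon, sealed tube; 11 in slight excess
Reagents that add atoms: none
Why: This is a Danheiser benzannulation of a cyclobutenone with a siloxyalkyne, the closest known reaction type; a 3-siloxy group on the cyclobutenone partner is a less common member of that substrate class. Heating opens 13 by 4π electrocyclic ring opening (the bond between the CH2 group and the carbonyl carbon, C1–C2 in ring A numbering, breaks) to the vinylketene 14. The ketene of 14 adds to 11 in a [2+2] step in which the nucleophilic β-carbon of the ynol ether (C3) bonds to the ketene carbonyl carbon (C2) and the oxygen-bearing carbon (C4) bonds to C5, giving 15. Compound 15 opens reversibly to 16, and the isomer with the vinyl group cis to the ketene closes ring A by a thermal 6π electrocyclisation (C1 onto C2), so the six-membered ring forms by pericyclic closure; tautomerisation of 17 gives the phenol. No stereocentre is created, because the quaternary carbon of 15 is transient and the enol ether geometry is untouched. The only selectivity needed is the regiochemistry of the ketene–alkyne [2+2] step, which the polarisation of the siloxyalkyne secures; it puts the oxygens at C2, C4 and C6 and the arms at C3 and C5. A slight excess of 11 should intercept 14 as it forms and so hold back ketene dimerisation and acylation of the product phenol, while benzyl ethers and silyl enol ethers are spectators under neutral thermal conditions.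

Step 9
Reactants: 18 2,4-bis[(Ar-e)methyl]-3,5-bis{[tri(propan-2-yl)silyl]oxy}phenol
Product: 19 2,4-bis[(Ar-k)methyl]benzene-1,3,5-triol
Conditions: Bu4NF, AcOH, THF, 0 °C → rt, argon
Reagents that add atoms: none
Why: Fluoride-mediated desilylation cleaves the two aryl silyl ethers and the two silyl enol ethers in one operation through Si–F bond formation; acetic acid protonates the phenoxides and enolates as they form, so the electron-rich ring A triol does not sit in strong base, and exclusion of air guards against oxidation.

Step 10
Reactants: 19 2,4-bis[(Ar-k)methyl]benzene-1,3,5-triol; 20 butanenitrile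
Product: 22 1-{3,5-bis[(Ar-k)methyl]-2,4,6-trihydroxyphenyl}butan-1-one, via ketiminium chloride 21 (not isolated)
Conditions: HCl (g), ZnCl2 (cat.), Et2O, 0 °C; then H2O, 80 °C
Reagents that add atoms: water, O
Why: Hoesch acylation: the electrophile formed from 20 and HCl attacks C1, the only hydrogen-bearing ring carbon of 19 and part of a free phloroglucinol nucleus, and warm water hydrolyses the ketiminium salt to the ketone; unlike an AlCl3-mediated Friedel–Crafts acylation this should leave the benzyl ethers intact, so no benzyl cation is released that could alkylate C1.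

Step 11
Reactants: 22 1-{3,5-bis[(Ar-k)methyl]-2,4,6-trihydroxyphenyl}butan-1-one
Product: 23 1-{3,5-bis[(3-butanoyl-2,4-dihydroxy-6-methoxy-5-methylphenyl)methyl]-2,4,6-trihydroxyphenyl}butan-1-one (CNP0264591.0)
Conditions: H2 (1 atm), Pd/C, EtOAc–MeOH, rt
Reagents that add atoms: none
Why: Catalytic hydrogenolysis of the four aryl benzyl ethers under neutral conditions; the aryl ketones, each hydrogen-bonded to flanking hydroxyls once unveiled, and the diarylmethane C–C bonds should not be reduced if the reaction is stopped after four equivalents of hydrogen are taken up.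

## Compound list

1 | 2,4,6-trihydroxytoluene | Cc1c(O)cc(O)cc1O | starting material
2 | butanoyl chloride | CCCC(Cl)=O | starting material
3 | 1-(2,4,6-trihydroxy-3-methylphenyl)butan-1-one | CCCC(=O)c1c(O)cc(O)c(C)c1O | intermediate
4 | 1-(2,6-dihydroxy-4-methoxy-3-methylphenyl)butan-1-one (aspidinol) | CCCC(=O)c1c(O)cc(OC)c(C)c1O | intermediate
5 | 3-bromoprop-1-yne (propargyl bromide) | BrCC#C | starting material
6 | 1-[2,6-dihydroxy-4-methoxy-3-methyl-5-(prop-2-yn-1-yl)phenyl]butan-1-one | C#CCc1c(OC)c(C)c(O)c(C(=O)CCC)c1O | intermediate
7 | 1-[2,6-bis(benzyloxy)-4-methoxy-3-methyl-5-(prop-2-yn-1-yl)phenyl]butan-1-one | C#CCc1c(OC)c(C)c(OCc2ccccc2)c(C(=O)CCC)c1OCc1ccccc1 | intermediate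
8 | 3-(Ar-e)prop-1-yne, the (Z)-tert-butyldimethylsilyl enol ether of 7 | C#CCc1c(OC)c(C)c(OCc2ccccc2)c(/C(O[Si](C)(C)C(C)(C)C)=C/CC)c1OCc1ccccc1 | intermediate
9 | lithium 3-(Ar-e)prop-1-yn-1-ide | [Li]C#CCc1c(OC)c(C)c(OCc2ccccc2)c(/C(O[Si](C)(C)C(C)(C)C)=C/CC)c1OCc1ccccc1 | intermediate (not isolated)
10 | lithium 3-(Ar-e)prop-1-yn-1-olate | [Li]OC#CCc1c(OC)c(C)c(OCc2ccccc2)c(/C(O[Si](C)(C)C(C)(C)C)=C/CC)c1OCc1ccccc1 | intermediate (not isolated)
11 | {[3-(Ar-e)prop-1-yn-1-yl]oxy}tri(propan-2-yl)silane | CC(C)[Si](OC#CCc1c(OC)c(C)c(OCc2ccccc2)c(/C(O[Si](C)(C)C(C)(C)C)=C/CC)c1OCc1ccccc1)(C(C)C)C(C)C | intermediate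
12 | ketene (ethenone; gas generated from acetone by pyrolysis just before use) | C=C=O | starting material
13 | 2-[(Ar-e)methyl]-3-{[tri(propan-2-yl)silyl]oxy}cyclobut-2-en-1-one | O=C1CC(O[Si](C(C)C)(C(C)C)C(C)C)=C1Cc1c(OC)c(C)c(OCc2ccccc2)c(/C(O[Si](C)(C)C(C)(C)C)=C/CC)c1OCc1ccccc1 | intermediate
14 | 2-[(Ar-e)methyl]-3-{[tri(propan-2-yl)silyl]oxy}buta-1,3-dien-1-one | O=C=C(Cc1c(OC)c(C)c(OCc2ccccc2)c(/C(O[Si](C)(C)C(C)(C)C)=C/CC)c1OCc1ccccc1)C(=C)O[Si](C(C)C)(C(C)C)C(C)C | intermediate (not isolated)
15 | 2,4-bis[(Ar-e)methyl]-3-(triisopropylsiloxy)-4-[1-(triisopropylsiloxy)ethenyl]cyclobut-2-en-1-one (racemic at C4 of the four-membered ring) | O=C1C(Cc2c(OC)c(C)c(OCc3ccccc3)c(/C(O[Si](C)(C)C(C)(C)C)=C/CC)c2OCc2ccccc2)=C(O[Si](C(C)C)(C(C)C)C(C)C)C1(Cc1c(OC)c(C)c(OCc2ccccc2)c(/C(O[Si](C)(C)C(C)(C)C)=C/CC)c1OCc1ccccc1)C(=C)O[Si](C(C)C)(C(C)C)C(C)C | intermediate (not isolated)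
16 | 2,4-bis[(Ar-e)methyl]-3,5-bis(triisopropylsiloxy)hexa-1,3,5-trien-1-one, ketene and vinyl termini cis about the central double bond | O=C=C(Cc1c(OC)c(C)c(OCc2ccccc2)c(/C(O[Si](C)(C)C(C)(C)C)=C/CC)c1OCc1ccccc1)/C(O[Si](C(C)C)(C(C)C)C(C)C)=C(Cc1c(OC)c(C)c(OCc2ccccc2)c(/C(O[Si](C)(C)C(C)(C)C)=C/CC)c1OCc1ccccc1)\C(=C)O[Si](C(C)C)(C(C)C)C(C)C | intermediate (not isolated)
17 | 2,4-bis[(Ar-e)methyl]-3,5-bis(triisopropylsiloxy)cyclohexa-2,4-dien-1-one | O=C1CC(O[Si](C(C)C)(C(C)C)C(C)C)=C(Cc2c(OC)c(C)c(OCc3ccccc3)c(/C(O[Si](C)(C)C(C)(C)C)=C/CC)c2OCc2ccccc2)C(O[Si](C(C)C)(C(C)C)C(C)C)=C1Cc1c(OC)c(C)c(OCc2ccccc2)c(/C(O[Si](C)(C)C(C)(C)C)=C/CC)c1OCc1ccccc1 | intermediate (not isolated)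
18 | 2,4-bis[(Ar-e)methyl]-3,5-bis{[tri(propan-2-yl)silyl]oxy}phenol | Oc1cc(O[Si](C(C)C)(C(C)C)C(C)C)c(Cc2c(OC)c(C)c(OCc3ccccc3)c(/C(O[Si](C)(C)C(C)(C)C)=C/CC)c2OCc2ccccc2)c(O[Si](C(C)C)(C(C)C)C(C)C)c1Cc1c(OC)c(C)c(OCc2ccccc2)c(/C(O[Si](C)(C)C(C)(C)C)=C/CC)c1OCc1ccccc1 | intermediate
19 | 2,4-bis[(Ar-k)methyl]benzene-1,3,5-triol | Oc1cc(O)c(Cc2c(OC)c(C)c(OCc3ccccc3)c(C(=O)CCC)c2OCc2ccccc2)c(O)c1Cc1c(OC)c(C)c(OCc2ccccc2)c(C(=O)CCC)c1OCc1ccccc1 | intermediate
20 | butanenitrile | CCCC#N | starting material
21 | 1-{3,5-bis[(Ar-k)methyl]-2,4,6-trihydroxyphenyl}butan-1-iminium chloride | CCCC(=[NH2+])c1c(O)c(Cc2c(OC)c(C)c(OCc3ccccc3)c(C(=O)CCC)c2OCc2ccccc2)c(O)c(Cc2c(OC)c(C)c(OCc3ccccc3)c(C(=O)CCC)c2OCc2ccccc2)c1O.[Cl-] | intermediate (not isolated)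
22 | 1-{3,5-bis[(Ar-k)methyl]-2,4,6-trihydroxyphenyl}butan-1-one | CCCC(=O)c1c(O)c(Cc2c(OC)c(C)c(OCc3ccccc3)c(C(=O)CCC)c2OCc2ccccc2)c(O)c(Cc2c(OC)c(C)c(OCc3ccccc3)c(C(=O)CCC)c2OCc2ccccc2)c1O | intermediate
23 | 1-{3,5-bis[(3-butanoyl-2,4-dihydroxy-6-methoxy-5-methylphenyl)methyl]-2,4,6-trihydroxyphenyl}butan-1-one (CNP0264591.0) | CCCC(=O)c1c(O)c(Cc2c(O)c(C(=O)CCC)c(O)c(C)c2OC)c(O)c(Cc2c(O)c(C(=O)CCC)c(O)c(C)c2OC)c1O | target

## Step count and least certain steps

Total: 11 steps. Longest linear sequence: 11 steps (1 → 3 → 4 → 6 → 7 → 8 → 11 → 13 → 18 → 19 → 22 → 23); compound 11 enters twice, in steps 7 and 8.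

Step 8 (key step). The push–pull 3-siloxycyclobutenone may open only at temperatures where the siloxyalkyne begins to rearrange by silyl shift to a silylketene. The vinylketene may also dimerise or acylate the product phenol instead of meeting the crowded alkyne, and traces of moisture would hydrolyse 13 to a cyclobutanedione. The fallback gives up the benzannulation; it sets out from 4 and comes back to the route at 23. A Mannich reaction of 4 with aqueous formaldehyde and dimethylamine in ethanol should give 1-{3-[(dimethylamino)methyl]-2,6-dihydroxy-4-methoxy-5-methylphenyl}butan-1-one F1. Heating two equivalents of F1 with commercial 1-(2,4,6-trihydroxyphenyl)butan-1-one F2 in dioxane should expel dimethylamine, generate the ortho-quinone methide and alkylate both free ring carbons of F2, giving 23 directly.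

Step 6. Oxygen transfer from the peroxide to the acetylide may be incomplete. Proton transfer from the doubly activated CH2 may lead to isomerisation toward an allene, silylation may occur on carbon to give a silylketene, and the silyl enol ether may be lost on work-up. The fallback reaches the ynolate by Kowalski ester homologation; it sets out from 4 and comes back at 10. Iodination of 4 with N-iodosuccinimide should give 1-(2,6-dihydroxy-3-iodo-4-methoxy-5-methylphenyl)butan-1-one F3, and benzylation as in step 4 then gives 1-[2,6-bis(benzyloxy)-3-iodo-4-methoxy-5-methylphenyl]butan-1-one F4. Negishi coupling of F4 with the Reformatsky reagent BrZnCH2CO2Et (Pd(dba)2, P(t-Bu)3, THF) gives ethyl 2-(Ar-k)acetate F5, and soft enolisation as in step 5 gives ethyl 2-(Ar-e)acetate F6. Treatment of F6 with CH2Br2 and lithium 2,2,6,6-tetramethylpiperidide at −78 °C, then LiN(SiMe3)2 and n-BuLi with warming, should rearrange the dibromo ketone enolate to 10, which is silylated as in step 6.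

Step 3. Alkylation may go to oxygen instead of carbon, a second alkylation may dearomatise the ring at a substituted carbon, and base may isomerise the propargyl group to an allene. The fallback is a Nicholas reaction under acidic conditions; it sets out from 4 and comes back at 6. Co2(CO)8 and prop-2-yn-1-ol in CH2Cl2 give hexacarbonyl(μ-prop-2-yn-1-ol)dicobalt F7. With BF3·OEt2 at 0 °C, F7 should alkylate the free ring carbon of 4 to give the hexacarbonyldicobalt-complexed propargyl arene F8, which is the cobalt complex of 6. Oxidative removal of cobalt from F8 with Fe(NO3)3·9H2O in ethanol then releases 6.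

Step 10. Attack at C1 may be slow, and prolonged exposure to HCl could cause acidolysis of benzyl ethers ortho to the ketones or ipso-protonation of ring A with loss of a bridge. The fallback reverses the order of the last two operations; it sets out from 19 and comes back at 23. Hydrogenolysis of 19 (H2, Pd/C) should give 2,4-bis[(3-butanoyl-2,4-dihydroxy-6-methoxy-5-methylphenyl)methyl]benzene-1,3,5-triol F9. Classical Friedel–Crafts acylation of F9 with 2 and AlCl3 in PhNO2 at its only free ring carbon, now with no benzyl ethers to cleave, gives 23.

## Further compounds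

F1 | step 8 | 1-{3-[(dimethylamino)methyl]-2,6-dihydroxy-4-methoxy-5-methylphenyl}butan-1-one | CCCC(=O)c1c(O)c(CN(C)C)c(OC)c(C)c1O
F2 | step 8 | 1-(2,4,6-trihydroxyphenyl)butan-1-one (purchased) | CCCC(=O)c1c(O)cc(O)cc1O
F3 | step 6 | 1-(2,6-dihydroxy-3-iodo-4-methoxy-5-methylphenyl)butan-1-one | CCCC(=O)c1c(O)c(I)c(OC)c(C)c1O
F4 | step 6 | 1-[2,6-bis(benzyloxy)-3-iodo-4-methoxy-5-methylphenyl]butan-1-one | CCCC(=O)c1c(OCc2ccccc2)c(I)c(OC)c(C)c1OCc1ccccc1
F5 | step 6 | ethyl 2-(Ar-k)acetate | CCOC(=O)Cc1c(OC)c(C)c(OCc2ccccc2)c(C(=O)CCC)c1OCc1ccccc1
F6 | step 6 | ethyl 2-(Ar-e)acetate | CCOC(=O)Cc1c(OC)c(C)c(OCc2ccccc2)c(/C(O[Si](C)(C)C(C)(C)C)=C/CC)c1OCc1ccccc1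
F7 | step 3 | hexacarbonyl(μ-prop-2-yn-1-ol)dicobalt | OC[C]12[CH]3[Co]1(=C=O)(=C=O)(=C=O)[Co]23(=C=O)(=C=O)=C=O
F8 | step 3 | hexacarbonyldicobalt complex of 6 | CCCC(=O)c1c(O)c(C[C]23[CH]4[Co]2(=C=O)(=C=O)(=C=O)[Co]34(=C=O)(=C=O)=C=O)c(OC)c(C)c1O
F9 | step 10 | 2,4-bis[(3-butanoyl-2,4-dihydroxy-6-methoxy-5-methylphenyl)methyl]benzene-1,3,5-triol | Oc1cc(O)c(Cc2c(OC)c(C)c(O)c(C(=O)CCC)c2O)c(O)c1Cc1c(OC)c(C)c(O)c(C(=O)CCC)c1O
A1 | alternative 1 | 6'-O-desmethyl trimer with ring A as tribenzyl ether | CCCC(=O)c1c(OCc2ccccc2)c(Cc2c(O)c(C(=O)CCC)c(O)c(C)c2O)c(OCc2ccccc2)c(Cc2c(O)c(C(=O)CCC)c(O)c(C)c2O)c1OCc1ccccc1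
A2 | alternative 1 | ring A bis(β-keto ester), dimethyl ester, mixture of stereoisomers at the two enolisable methine carbons | CCCC(=O)c1c(OCc2ccccc2)c(CCC(=O)C(C)C(=O)OC)c(OCc2ccccc2)c(CCC(=O)C(C)C(=O)OC)c1OCc1ccccc1
A3 | alternative 1 | methyl 3-oxohexanoate | CCCC(=O)CC(=O)OC
A4 | alternative 2 | hepta-O-benzyl target | CCCC(=O)c1c(OCc2ccccc2)c(Cc2c(OCc3ccccc3)c(C(=O)CCC)c(OCc3ccccc3)c(C)c2OC)c(OCc2ccccc2)c(Cc2c(OCc3ccccc3)c(C(=O)CCC)c(OCc3ccccc3)c(C)c2OC)c1OCc1ccccc1
A5 | alternative 2 | 1-{2,6-bis(benzyloxy)-3-[3-(benzyloxy)prop-2-yn-1-yl]-4-methoxy-5-methylphenyl}butan-1-one | COc1c(C)c(OCc2ccccc2)c(C(=O)CCC)c(OCc2ccccc2)c1CC#COCc1ccccc1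
A6 | alternative 2 | 1-(benzyloxy)hex-1-yn-3-one | CCCC(=O)C#COCc1ccccc1
A7 | alternative 2 | bis[(1Z,5Z)-cycloocta-1,5-diene]rhodium tetrafluoroborate | [Rh+].C1C/C=C\CC/C=C\1.C1C/C=C\CC/C=C\1.F[B-](F)(F)F
A8 | alternative 3 | target with the three ring A hydroxyls as benzyl ethers | CCCC(=O)c1c(OCc2ccccc2)c(Cc2c(O)c(C(=O)CCC)c(O)c(C)c2OC)c(OCc2ccccc2)c(Cc2c(O)c(C(=O)CCC)c(O)c(C)c2OC)c1OCc1ccccc1
A9 | alternative 3 | ring A tribenzyl ether carrying two [4-methoxy-5-methyl-2-oxo-6-(2-oxopentyl)-2H-pyran-3-yl]methyl groups | CCCC(=O)c1c(OCc2ccccc2)c(Cc2c(OC)c(C)c(CC(=O)CCC)oc2=O)c(OCc2ccccc2)c(Cc2c(OC)c(C)c(CC(=O)CCC)oc2=O)c1OCc1ccccc1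
A10 | alternative 3 | magnesium dimethoxide | CO[Mg]OC
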